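Reading across is the easy step: 120 s in the two earlier runs is the asked time of the new flask.

| setting | birch | elm | flask |
|---|---|---|---|
| starting material | 0.026 M | 0.10 M | 0.052 M |
| reagent | 0.0624 M | 0.0624 M | 0.0624 M |
| scavenger | 0.026 M | 0.026 M | 0.0260 M |
| remark | run made earlier | run made earlier |  |
| time |  |  | 2.0 min |

| run | time / s | starting material / % | product / % |
|---|---|---|---|
| birch | 15.0 | 97.7 | 1.8 |
| birch | 30.0 | 94.8 | 5.1 |
| birch | 50.0 | 91.6 | 5.8 |
| birch | 60.0 | 92.9 | 8.1 |
| birch | 80.0 | 89.6 | 9.0 |
| birch | 90.0 | 90.3 | 10.3 |
| birch | 120 | 87.5 | 14.1 |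
| elm | 10.0 | 97.9 | 2.0 |
| elm | 15.0 | 96.9 | 1.5 |
| elm | 20.0 | 95.8 | 1.4 |
| elm | 30.0 | 96.3 | 4.6 |
| elm | 50.0 | 97.1 | 4.7 |
| elm | 80.0 | 95.5 | 3.8 |
| elm | 120 | 93.8 | 3.9 |

(readings scatter by 1 percentage point)

- part of the starting material that has reacted at 2.0 min
- share of the unused reagent that is free and not bound as idle adduct, at 2.0 min

- the earlier runs do not show how much of reagent is bound; that part of a forecast is a guess

By then birch had lost 12.5% of its starting material and elm 6.20%. The elm charge was 3.85 times the birch charge, and the reacted part was 2.02 times smaller, close to the square root of the charge ratio, 1.96. Both runs and the flask shared the same reagent and scavenger, so I read an order of 0.5 in starting material. My transferred conversion is a run's reacted part times the square root of its charge over the flask's. Birch gave 8.84% and elm 8.60%, with a mean of 8.72%.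

The forecast gave 9% reacted and 45% free, adding: “The free share is largely a guess”.

The flask gave 9.30% reacted and 98.9% free, with 6.16 × 10⁻⁴ M of idle adduct standing at 2.00 min.

    starting material ⇌ intermediate + leaving ligand (K = 6.80 × 10⁻⁶ M, k = 0.0340 s⁻¹)
    reagent + intermediate → product (k = 1.60 L mol⁻¹ s⁻¹)
    reagent + leaving ligand ⇌ idle adduct, settled at all times (K = 11.0 L mol⁻¹)
    scavenger + leaving ligand → scavenged by-product (k = 1.30 L mol⁻¹ s⁻¹)

My 8.72% fell 0.58 percentage points short of the flask. At 2.0 min the flask formed product at 0.0341 min⁻¹ of its charge and scavenged leaving ligand at about the same 0.0334 min⁻¹, while intermediate times leaving ligand over starting material stood near 6.8 × 10⁻⁶ M. Taken as exact, those two relations give a rate that goes as the square root of reagent times scavenger times starting material, so with scavenger, starting material and time held, my transfer scales as the square root of reagent. A neighbouring flask held 0.016 M of reagent, its other charges and time as before; the transfer became 4.41%, and that flask gave 4.94%.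

The data are calculated on assumed constants; scatter was added.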